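**Retrosynthetic overview**

1. Target 33 ⇒ bis-lactone 31 (C20 methyl by trans-selective lactone enolate methylation) ⇒ 1,4-diol 29 ⇒ homoallylic alcohol 27.
2. Key C18–C19 bond: intermolecular, reagent-controlled carbonyl allylation of the ring A–D pyrrole-carbaldehyde 25 with an allylborane; 25 ⇐ Vilsmeier formylation of 23.
3. 23 ⇐ 20 (C13 methyl by α-methylenation, then convex-face hydrogenation); ring A by N4–C5 alkylation of NH-pyrrole 19; ring B by Paal–Knorr condensation of keto-aldehyde 16.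
4. 16 ⇐ one ozonolysis of 15 (C9a=CH2 and C1-allyl); ring D from ketone 11 by C12 enolate alkylation and equatorial hydride delivery/lactonisation (sets C12, C11).
5. Ring C stereocentres C9/C10 from catalytic asymmetric Et2Zn 1,4-addition/allylation of enone 1. Ring order: C (present in 1) → D → B → A → E.

Assumption: atoms carry the stenine-type labels (N4; C5–C8 azepane CH2; C9; pyrrole C9a, C1, C2, C3; C10 ethyl-bearing; C11 O-bearing; C12; C13; C14 ring D C=O; C18–C21 side lactone), the target is 9R,10R,11R,12S,13S,18R,20S, rings are A azepane, B pyrrole, C cyclohexane, D fused lactone, E side lactone, and enone 1 is bought.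

**Step 1**
Reactants: 1 1,4-dioxaspiro[4.5]dec-6-en-8-one
Product: 3 (6R,7R)-6-ethyl-7-(prop-2-en-1-yl)-1,4-dioxaspiro[4.5]decan-8-one, via ethylzinc enolate 2 (not isolated)
Conditions: Et2Zn, Cu(OTf)2 (2 mol%), (S,R,R)-O,O'-(1,1'-binaphthyl-2,2'-diyl) N,N-bis(1-phenylethyl)phosphoramidite (4 mol%), toluene, −30 °C; then allyl acetate, Pd(PPh3)4 (4 mol%), 0 °C
Reagents that add atoms: diethylzinc, CC[Zn]CC; allyl acetate, CC(=O)OCC=C
Why: Copper–phosphoramidite-catalysed enantioselective 1,4-addition sets C10 (ethyl goes to the enone face that gives (S)-3-ethylcyclohexanone from cyclohexenone with this ligand), and the zinc enolate is allylated through a π-allylpalladium species (Tsuji–Trost) anti to the new ethyl group, giving the 9,10-trans ketone.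

**Step 2**
Reactants: 4 (Z)-but-2-ene-1,4-diol
Product: 5 (Z)-1,4-bis(tert-butyldiphenylsilyloxy)but-2-ene
Conditions: t-BuPh2SiCl (2.2 equiv), imidazole, DMF, 23 °C
Reagents that add atoms: tert-butyl(chloro)diphenylsilane, CC(C)(C)[Si](Cl)(c1ccccc1)c1ccccc1
Why: Standard imidazole-promoted silylation of both primary alcohols gives a symmetrical internal olefin partner for cross-metathesis.

**Step 3**
Reactants: 3 (6R,7R)-6-ethyl-7-(prop-2-en-1-yl)-1,4-dioxaspiro[4.5]decan-8-one; 5 (Z)-1,4-bis(tert-butyldiphenylsilyloxy)but-2-ene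
Product: 6 (6R,7R)-7-[(2E)-4-(tert-butyldiphenylsilyloxy)but-2-en-1-yl]-6-ethyl-1,4-dioxaspiro[4.5]decan-8-one
Conditions: second-generation Grubbs catalyst RuCl2(=CHPh)(PCy3)(H2IMes) (5 mol%), 5 (3 equiv), CH2Cl2, 40 °C
Reagents that add atoms: none
Why: Olefin cross-metathesis of the terminal allyl group with a symmetrical 1,4-dioxygenated butene extends the C9 chain to the four carbons C8–C5 (E/Z ratio is irrelevant because the alkene is reduced next).

**Step 4**
Reactants: 6 (6R,7R)-7-[(2E)-4-(tert-butyldiphenylsilyloxy)but-2-en-1-yl]-6-ethyl-1,4-dioxaspiro[4.5]decan-8-one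
Product: 7 (6R,7R)-7-[4-(tert-butyldiphenylsilyloxy)butyl]-6-ethyl-1,4-dioxaspiro[4.5]decan-8-one
Conditions: H2 (1 atm), Pd/C (10%), EtOAc, 23 °C
Reagents that add atoms: none
Why: Heterogeneous catalytic hydrogenation saturates the only C=C bond and leaves ketone, ketal and silyl ether untouched.

**Step 5**
Reactants: 7 (6R,7R)-7-[4-(tert-butyldiphenylsilyloxy)butyl]-6-ethyl-1,4-dioxaspiro[4.5]decan-8-one
Product: 9 (6R,7R,9S)-7-[4-(tert-butyldiphenylsilyloxy)butyl]-6-ethyl-9-(prop-2-en-1-yl)-1,4-dioxaspiro[4.5]decan-8-one, via lithium enolate 8 (not isolated)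
Conditions: LiN(i-Pr)2, THF, −78 °C; allyl bromide, −78 → 0 °C; then NaOMe (0.2 equiv), MeOH, 23 °C
Reagents that add atoms: allyl bromide, C=CCBr
Why: Kinetic deprotonation takes the CH2 at C1 rather than the substituted C9, enolate allylation installs the future C2–C3 unit, and methoxide equilibration gives the all-equatorial 2,6-cis ketone (C1 is a temporary stereocentre that later becomes a pyrrole carbon).

**Step 6**
Reactants: 9 (6R,7R,9S)-7-[4-(tert-butyldiphenylsilyloxy)butyl]-6-ethyl-9-(prop-2-en-1-yl)-1,4-dioxaspiro[4.5]decan-8-one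
Product: 10 (6R,7R,9S)-7-[4-(tert-butyldiphenylsilyloxy)butyl]-6-ethyl-8-methylidene-9-(prop-2-en-1-yl)-1,4-dioxaspiro[4.5]decane
Conditions: Ph3PCH3Br, KOt-Bu, toluene, 90 °C
Reagents that add atoms: methyltriphenylphosphonium bromide, C[P+](c1ccccc1)(c1ccccc1)c1ccccc1.[Br-]
Why: Wittig methylenation under the hot tert-butoxide conditions used for hindered ketones masks the C9a carbonyl as an exocyclic alkene that survives the enolate and hydride steps and is reopened by ozone in step 10.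

**Step 7**
Reactants: 10 (6R,7R,9S)-7-[4-(tert-butyldiphenylsilyloxy)butyl]-6-ethyl-8-methylidene-9-(prop-2-en-1-yl)-1,4-dioxaspiro[4.5]decane
Product: 11 (2R,3R,5S)-3-[4-(tert-butyldiphenylsilyloxy)butyl]-2-ethyl-4-methylidene-5-(prop-2-en-1-yl)cyclohexan-1-one
Conditions: aq. HCl (1 M), THF, 23 °C
Reagents that add atoms: water, O
Why: Mild acid hydrolysis of the dioxolane frees the C11 ketone while the tert-butyldiphenylsilyl ether and both alkenes persist.

**Step 8**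
Reactants: 11 (2R,3R,5S)-3-[4-(tert-butyldiphenylsilyloxy)butyl]-2-ethyl-4-methylidene-5-(prop-2-en-1-yl)cyclohexan-1-one
Product: 13 methyl 2-[(1S,3R,4R,6S)-4-[4-(tert-butyldiphenylsilyloxy)butyl]-3-ethyl-5-methylidene-2-oxo-6-(prop-2-en-1-yl)cyclohexyl]acetate, via lithium enolate 12 (not isolated)
Conditions: LiN(i-Pr)2, THF, −78 °C; BrCH2CO2Me, −78 → −30 °C; then DBU (0.1 equiv), CH2Cl2, 23 °C
Reagents that add atoms: methyl bromoacetate, COC(=O)CBr
Why: Kinetic enolisation occurs at the C12 methylene and not at the ethyl-bearing C10, and enolate alkylation anti to the neighbouring equatorial C1-allyl group puts CH2CO2Me equatorial and cis to ethyl, which is also the thermodynamic isomer that DBU secures because C9 and C1 cannot epimerise.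

**Step 9**
Reactants: 13 methyl 2-[(1S,3R,4R,6S)-4-[4-(tert-butyldiphenylsilyloxy)butyl]-3-ethyl-5-methylidene-2-oxo-6-(prop-2-en-1-yl)cyclohexyl]acetate
Product: 15 (3aS,4S,6R,7R,7aR)-6-[4-(tert-butyldiphenylsilyloxy)butyl]-7-ethyl-5-methylidene-4-(prop-2-en-1-yl)hexahydro-1-benzofuran-2(3H)-one, via lithium alkoxide 14 (not isolated)
Conditions: LiBH(s-Bu)3, THF, −78 → 23 °C; aq. NH4Cl
Reagents that add atoms: none
Why: The bulky hydride attacks the ketone flanked by two equatorial groups from the equatorial side, so the axial C11 alkoxide is cis to both ethyl and CH2CO2Me and closes the cis-fused γ-lactone (ring D) by intramolecular acyl substitution, fixing the all-cis C10/C11/C12 array.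

**Step 10**
Reactants: 15 (3aS,4S,6R,7R,7aR)-6-[4-(tert-butyldiphenylsilyloxy)butyl]-7-ethyl-5-methylidene-4-(prop-2-en-1-yl)hexahydro-1-benzofuran-2(3H)-one
Product: 16 2-[(3aS,4S,6R,7R,7aR)-6-[4-(tert-butyldiphenylsilyloxy)butyl]-7-ethyl-2,5-dioxooctahydro-1-benzofuran-4-yl]acetaldehyde
Conditions: O3, CH2Cl2/MeOH, −78 °C; then Me2S, −78 → 23 °C
Reagents that add atoms: ozone, O=[O+][O-]
Why: Ozonolysis with reductive work-up cleaves both terminal alkenes at once, unmasking the C9a ketone and turning the allyl group into the C3 aldehyde, which gives the 1,4-dicarbonyl needed for the pyrrole without any enolate chemistry on the lactone.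

**Step 11**
Reactants: 16 2-[(3aS,4S,6R,7R,7aR)-6-[4-(tert-butyldiphenylsilyloxy)butyl]-7-ethyl-2,5-dioxooctahydro-1-benzofuran-4-yl]acetaldehyde
Product: 17 γ-lactone of 2-[(4S,5R,6R,7R)-7-[4-(tert-butyldiphenylsilyloxy)butyl]-6-ethyl-5-hydroxy-4,5,6,7-tetrahydro-1H-indol-4-yl]acetic acid
Conditions: NH4OAc (10 equiv), AcOH (cat.), MeOH, 45 °C
Reagents that add atoms: ammonium acetate, CC(=O)[O-].[NH4+]
Why: Paal–Knorr condensation of the γ-keto aldehyde with ammonia builds the pyrrole (ring B) on C9a/C1, removes the temporary C1 stereocentre and leaves C9 in its stable trans relation to C10.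

**Step 12**
Reactants: 17 γ-lactone of 2-[(4S,5R,6R,7R)-7-[4-(tert-butyldiphenylsilyloxy)butyl]-6-ethyl-5-hydroxy-4,5,6,7-tetrahydro-1H-indol-4-yl]acetic acid
Product: 18 γ-lactone of 2-[(4S,5R,6R,7R)-6-ethyl-5-hydroxy-7-(4-hydroxybutyl)-4,5,6,7-tetrahydro-1H-indol-4-yl]acetic acid
Conditions: Bu4NF, AcOH, THF, 23 °C
Reagents that add atoms: none
Why: Buffered fluoride desilylation frees the primary alcohol without opening the lactone.

**Step 13**
Reactants: 18 γ-lactone of 2-[(4S,5R,6R,7R)-6-ethyl-5-hydroxy-7-(4-hydroxybutyl)-4,5,6,7-tetrahydro-1H-indol-4-yl]acetic acid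
Product: 19 γ-lactone of 2-[(4S,5R,6R,7R)-6-ethyl-5-hydroxy-7-[4-(methanesulfonyloxy)butyl]-4,5,6,7-tetrahydro-1H-indol-4-yl]acetic acid
Conditions: MsCl, Et3N, CH2Cl2, −20 °C
Reagents that add atoms: methanesulfonyl chloride, CS(=O)(=O)Cl
Why: Sulfonylation of the primary alcohol gives the leaving group at C5 while the pyrrole N–H does not react under amine base.

**Step 14**
Reactants: 19 γ-lactone of 2-[(4S,5R,6R,7R)-6-ethyl-5-hydroxy-7-[4-(methanesulfonyloxy)butyl]-4,5,6,7-tetrahydro-1H-indol-4-yl]acetic acid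
Product: 20 (9R,10R,11R,12S)-ring A–D lactone (C13 H2; C3–H)
Conditions: NaH (1.1 equiv), DMF (0.01 M), 0 → 23 °C
Reagents that add atoms: none
Why: Intramolecular N-alkylation (7-exo-tet) of the pyrrolyl anion by the primary mesylate closes the azepane (ring A), with high dilution suppressing dimers.

**Step 15**
Reactants: 20 (9R,10R,11R,12S)-ring A–D lactone (C13 H2; C3–H)
Product: 22 (9R,10R,11R,12R)-13-methylidene ring A–D lactone, via sodium formyl-lactone enolate 21 (not isolated)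
Conditions: NaH, HCO2Et, EtOH (cat.), THF, 0 → 23 °C; then (CH2O)n, THF, 65 °C
Reagents that add atoms: formaldehyde (as paraformaldehyde), C=O
Why: Crossed Claisen condensation of the lactone with ethyl formate followed by aldol addition to formaldehyde and loss of formate gives the α-methylene lactone without an iminium electrophile that would attack the pyrrole.

**Step 16**
Reactants: 22 (9R,10R,11R,12R)-13-methylidene ring A–D lactone
Product: 23 (9R,10R,11R,12S,13S)-13-methyl ring A–D lactone (target lacking ring E)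
Conditions: H2 (1 atm), Pd/C (10%), EtOAc, 23 °C
Reagents that add atoms: none
Why: Hydrogen adds to the exocyclic alkene from the convex face of the cis-fused bicyclic lactone (the face of H11 and H12), so the new methyl sits on the concave face cis to C1 (13S), the epimer that enolate methylation would not give.

**Step 17**
Reactants: 23 (9R,10R,11R,12S,13S)-13-methyl ring A–D lactone (target lacking ring E)
Product: 25 (9R,10R,11R,12S,13S)-3-formyl ring A–D lactone, via iminium salt 24 (not isolated)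
Conditions: POCl3, DMF, ClCH2CH2Cl, 0 → 23 °C; then aq. NaOAc, 40 °C
Reagents that add atoms: N,N-dimethylformamide, CN(C)C=O; water, O
Why: Vilsmeier–Haack formylation attacks the only free pyrrole α-position (C3) and the iminium salt is hydrolysed to the aldehyde under buffered conditions that spare the lactone.

**Step 18**
Reactants: 25 (9R,10R,11R,12S,13S)-3-formyl ring A–D lactone
Product: 27 (9R,10R,11R,12S,13S)-3-[(1R)-1-hydroxybut-3-en-1-yl] ring A–D lactone, via borinate 26 (not isolated)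
Conditions: (+)-Ipc2BOMe [from (−)-α-pinene], allylMgBr, Et2O, −78 → 23 °C; then 25, −78 °C; then HOCH2CH2NH2, 23 °C
Reagents that add atoms: allylmagnesium bromide, C=CC[Mg]Br
Why: Brown allylboration joins the ring A–D aldehyde and the C3 allyl fragment through a closed chair (Zimmerman–Traxler) transition state in which this isopinocampheyl reagent adds to the Re face of an aryl-type aldehyde, giving 18R under reagent control at −78 °C and without acid, which the pyrrolyl carbinol would not tolerate.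

**Step 19**
Reactants: 27 (9R,10R,11R,12S,13S)-3-[(1R)-1-hydroxybut-3-en-1-yl] ring A–D lactone
Product: 29 (9R,10R,11R,12S,13S)-3-[(1R)-1,4-dihydroxybutyl] ring A–D lactone, via bis(9-BBN) adduct 28 (not isolated)
Conditions: 9-BBN-H (3 equiv), THF, 0 → 23 °C; then NaBO3·4H2O, H2O, 23 °C
Reagents that add atoms: sodium perborate, [Na+].[O-]OB=O
Why: Anti-Markovnikov hydroboration of the terminal alkene with a borane that does not reduce lactones, followed by mild perborate oxidation, delivers the primary alcohol at C21.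

**Step 20**
Reactants: 29 (9R,10R,11R,12S,13S)-3-[(1R)-1,4-dihydroxybutyl] ring A–D lactone
Product: 31 (9R,10R,11R,12S,13S)-3-[(2R)-5-oxooxolan-2-yl] ring A–D lactone (20-demethyl target), via lactol 30 (not isolated)
Conditions: TEMPO (0.2 equiv), PhI(OAc)2 (2.5 equiv), NaHCO3, CH2Cl2, 23 °C
Reagents that add atoms: none
Why: Oxoammonium (TEMPO) oxidation is selective for the unhindered primary alcohol, the hydroxy aldehyde closes to the lactol and this is oxidised on to the γ-lactone (ring E) with C18 untouched.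

**Step 21**
Reactants: 31 (9R,10R,11R,12S,13S)-3-[(2R)-5-oxooxolan-2-yl] ring A–D lactone (20-demethyl target)
Product: 33 CNP0232452.1 (9R,10R,11R,12S,13S,18R,20S), via lithium enolate 32 (not isolated)
Conditions: LiN(i-Pr)2 (1.05 equiv), THF, −78 °C; MeI, −78 → −40 °C
Reagents that add atoms: iodomethane, CI
Why: Kinetic deprotonation takes the CH2 of the side lactone in preference to the tertiary C13–H of ring D, and enolate alkylation occurs anti to the C18 pyrrolyl group, giving the trans-3,5-disubstituted lactone (20S).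

**Compound list**

1 | 1,4-dioxaspiro[4.5]dec-6-en-8-one | O=C1C=CC2(CC1)OCCO2 | starting material
2 | ethyl{[(6R)-6-ethyl-1,4-dioxaspiro[4.5]dec-7-en-8-yl]oxy}zinc (ethylzinc enolate) | CC[C@H]1C2(OCCO2)CCC(O[Zn]CC)=C1 | intermediate
3 | (6R,7R)-6-ethyl-7-(prop-2-en-1-yl)-1,4-dioxaspiro[4.5]decan-8-one | CC[C@H]1C2(OCCO2)CCC(=O)[C@@H]1CC=C | intermediate
4 | (Z)-but-2-ene-1,4-diol | OC/C=C\CO | starting material
5 | (Z)-1,4-bis(tert-butyldiphenylsilyloxy)but-2-ene | CC(C)(C)[Si](c1ccccc1)(c1ccccc1)OC/C=C\CO[Si](c1ccccc1)(c1ccccc1)C(C)(C)C | intermediate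
6 | (6R,7R)-7-[(2E)-4-(tert-butyldiphenylsilyloxy)but-2-en-1-yl]-6-ethyl-1,4-dioxaspiro[4.5]decan-8-one | CC[C@H]1C2(OCCO2)CCC(=O)[C@@H]1C/C=C/CO[Si](c1ccccc1)(c1ccccc1)C(C)(C)C | intermediate
7 | (6R,7R)-7-[4-(tert-butyldiphenylsilyloxy)butyl]-6-ethyl-1,4-dioxaspiro[4.5]decan-8-one | CC[C@H]1C2(OCCO2)CCC(=O)[C@@H]1CCCCO[Si](c1ccccc1)(c1ccccc1)C(C)(C)C | intermediate
8 | lithium enolate of 7 (C8=C9 enolate of the spiro ketone) | CC[C@H]1C2(OCCO2)CC=C(O[Li])[C@@H]1CCCCO[Si](c1ccccc1)(c1ccccc1)C(C)(C)C | intermediate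
9 | (6R,7R,9S)-7-[4-(tert-butyldiphenylsilyloxy)butyl]-6-ethyl-9-(prop-2-en-1-yl)-1,4-dioxaspiro[4.5]decan-8-one | CC[C@H]1C2(OCCO2)C[C@H](CC=C)C(=O)[C@@H]1CCCCO[Si](c1ccccc1)(c1ccccc1)C(C)(C)C | intermediate
10 | (6R,7R,9S)-7-[4-(tert-butyldiphenylsilyloxy)butyl]-6-ethyl-8-methylidene-9-(prop-2-en-1-yl)-1,4-dioxaspiro[4.5]decane | CC[C@H]1C2(OCCO2)C[C@H](CC=C)C(=C)[C@@H]1CCCCO[Si](c1ccccc1)(c1ccccc1)C(C)(C)C | intermediate
11 | (2R,3R,5S)-3-[4-(tert-butyldiphenylsilyloxy)butyl]-2-ethyl-4-methylidene-5-(prop-2-en-1-yl)cyclohexan-1-one | CC[C@H]1C(=O)C[C@H](CC=C)C(=C)[C@@H]1CCCCO[Si](c1ccccc1)(c1ccccc1)C(C)(C)C | intermediate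
12 | lithium enolate of 11 (C1=C6 enolate, away from the ethyl-bearing carbon) | CC[C@H]1C(O[Li])=C[C@H](CC=C)C(=C)[C@@H]1CCCCO[Si](c1ccccc1)(c1ccccc1)C(C)(C)C | intermediate
13 | methyl 2-[(1S,3R,4R,6S)-4-[4-(tert-butyldiphenylsilyloxy)butyl]-3-ethyl-5-methylidene-2-oxo-6-(prop-2-en-1-yl)cyclohexyl]acetate | CC[C@H]1C(=O)[C@@H](CC(=O)OC)[C@H](CC=C)C(=C)[C@@H]1CCCCO[Si](c1ccccc1)(c1ccccc1)C(C)(C)C | intermediate
14 | lithium alkoxide of methyl 2-[(1S,2R,3R,4R,6S)-4-[4-(tert-butyldiphenylsilyloxy)butyl]-3-ethyl-2-hydroxy-5-methylidene-6-(prop-2-en-1-yl)cyclohexyl]acetate | CC[C@H]1[C@@H](O[Li])[C@@H](CC(=O)OC)[C@H](CC=C)C(=C)[C@@H]1CCCCO[Si](c1ccccc1)(c1ccccc1)C(C)(C)C | intermediate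
15 | (3aS,4S,6R,7R,7aR)-6-[4-(tert-butyldiphenylsilyloxy)butyl]-7-ethyl-5-methylidene-4-(prop-2-en-1-yl)hexahydro-1-benzofuran-2(3H)-one | CC[C@H]1[C@H]2OC(=O)C[C@H]2[C@H](CC=C)C(=C)[C@@H]1CCCCO[Si](c1ccccc1)(c1ccccc1)C(C)(C)C | intermediate
16 | 2-[(3aS,4S,6R,7R,7aR)-6-[4-(tert-butyldiphenylsilyloxy)butyl]-7-ethyl-2,5-dioxooctahydro-1-benzofuran-4-yl]acetaldehyde | CC[C@H]1[C@H]2OC(=O)C[C@H]2[C@H](CC=O)C(=O)[C@@H]1CCCCO[Si](c1ccccc1)(c1ccccc1)C(C)(C)C | intermediate
17 | γ-lactone of 2-[(4S,5R,6R,7R)-7-[4-(tert-butyldiphenylsilyloxy)butyl]-6-ethyl-5-hydroxy-4,5,6,7-tetrahydro-1H-indol-4-yl]acetic acid | CC[C@H]1[C@H]2OC(=O)C[C@H]2c2cc[nH]c2[C@@H]1CCCCO[Si](c1ccccc1)(c1ccccc1)C(C)(C)C | intermediate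
18 | γ-lactone of 2-[(4S,5R,6R,7R)-6-ethyl-5-hydroxy-7-(4-hydroxybutyl)-4,5,6,7-tetrahydro-1H-indol-4-yl]acetic acid | CC[C@H]1[C@H]2OC(=O)C[C@H]2c2cc[nH]c2[C@@H]1CCCCO | intermediate
19 | γ-lactone of 2-[(4S,5R,6R,7R)-6-ethyl-5-hydroxy-7-[4-(methanesulfonyloxy)butyl]-4,5,6,7-tetrahydro-1H-indol-4-yl]acetic acid | CC[C@H]1[C@H]2OC(=O)C[C@H]2c2cc[nH]c2[C@@H]1CCCCOS(C)(=O)=O | intermediate
20 | (9R,10R,11R,12S)-ring A–D lactone: target lacking the C13 methyl and ring E (C13 H2; C3–H) | CC[C@H]1[C@H]2OC(=O)C[C@H]2c2ccn3c2[C@@H]1CCCC3 | intermediate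
21 | sodium enolate of the 13-formyl derivative of 20 (13-oxidomethylidene lactone) | CC[C@H]1[C@H]2OC(=O)C(=C[O-])[C@H]2c2ccn3c2[C@@H]1CCCC3.[Na+] | intermediate
22 | (9R,10R,11R,12R)-13-methylidene ring A–D lactone | CC[C@H]1[C@H]2OC(=O)C(=C)[C@H]2c2ccn3c2[C@@H]1CCCC3 | intermediate
23 | (9R,10R,11R,12S,13S)-13-methyl ring A–D lactone: target lacking ring E (C3–H) | CC[C@H]1[C@H]2OC(=O)[C@@H](C)[C@H]2c2ccn3c2[C@@H]1CCCC3 | intermediate
24 | 3-(dimethyliminiomethyl) derivative of 23, dichlorophosphate salt | CC[C@H]1[C@H]2OC(=O)[C@@H](C)[C@H]2c2cc(C=[N+](C)C)n3c2[C@@H]1CCCC3.[O-]P(=O)(Cl)Cl | intermediate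
25 | (9R,10R,11R,12S,13S)-3-formyl ring A–D lactone | CC[C@H]1[C@H]2OC(=O)[C@@H](C)[C@H]2c2cc(C=O)n3c2[C@@H]1CCCC3 | intermediate
26 | (18R)-O-[bis(isopinocampheyl)boryl] derivative of 27 (borinate) | CC[C@H]1[C@H]2OC(=O)[C@@H](C)[C@H]2c2cc([C@H](OB([C@H]3C[C@H]4C[C@@H]([C@@H]3C)C4(C)C)[C@H]3C[C@H]4C[C@@H]([C@@H]3C)C4(C)C)CC=C)n3c2[C@@H]1CCCC3 | intermediate
27 | (9R,10R,11R,12S,13S)-3-[(1R)-1-hydroxybut-3-en-1-yl] ring A–D lactone | CC[C@H]1[C@H]2OC(=O)[C@@H](C)[C@H]2c2cc([C@H](O)CC=C)n3c2[C@@H]1CCCC3 | intermediate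
28 | bis(9-borabicyclo[3.3.1]nonan-9-yl) adduct of 27 (O18–B and C21–B) | CC[C@H]1[C@H]2OC(=O)[C@@H](C)[C@H]2c2cc([C@H](OB3C4CCCC3CCC4)CCCB3C4CCCC3CCC4)n3c2[C@@H]1CCCC3 | intermediate
29 | (9R,10R,11R,12S,13S)-3-[(1R)-1,4-dihydroxybutyl] ring A–D lactone | CC[C@H]1[C@H]2OC(=O)[C@@H](C)[C@H]2c2cc([C@H](O)CCCO)n3c2[C@@H]1CCCC3 | intermediate
30 | (9R,10R,11R,12S,13S)-3-[(2R)-5-hydroxyoxolan-2-yl] ring A–D lactone (lactol) | CC[C@H]1[C@H]2OC(=O)[C@@H](C)[C@H]2c2cc([C@H]3CCC(O)O3)n3c2[C@@H]1CCCC3 | intermediate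
31 | (9R,10R,11R,12S,13S)-3-[(2R)-5-oxooxolan-2-yl] ring A–D lactone (20-demethyl target) | CC[C@H]1[C@H]2OC(=O)[C@@H](C)[C@H]2c2cc([C@H]3CCC(=O)O3)n3c2[C@@H]1CCCC3 | intermediate
32 | lithium enolate of the ring E lactone of 31 | CC[C@H]1[C@H]2OC(=O)[C@@H](C)[C@H]2c2cc([C@H]3CC=C(O[Li])O3)n3c2[C@@H]1CCCC3 | intermediate
33 | CNP0232452.1 (9R,10R,11R,12S,13S,18R,20S) | CC[C@H]1[C@H]2OC(=O)[C@@H](C)[C@H]2c2cc([C@H]3C[C@H](C)C(=O)O3)n3c2[C@@H]1CCCC3 | target

**Totals**

Total step count: 21. Longest linear sequence: 20 steps (steps 1 and 3–21, from enone 1); step 2 is a one-step side branch.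

**Three steps most likely to fail**

Step 14 (closing the seven-membered ring A by N-alkylation, with a base next to an enolisable lactone). The fallback sets out from lactone 15 and comes back at 20, forming both N–C bonds by condensation instead of alkylation. Bu4NF/AcOH gives the primary alcohol (3aS,4S,6R,7R,7aR)-7-ethyl-6-(4-hydroxybutyl)-5-methylidene-4-(prop-2-en-1-yl)hexahydro-1-benzofuran-2(3H)-one F1. MsCl/Et3N gives the mesylate F2 and NaN3 in DMF the azide F3. Ozonolysis with Me2S work-up gives the azido keto-aldehyde F4. Staudinger reduction (PPh3, THF/H2O), then AcOH at 50 °C, releases the amino keto-aldehyde F5 (not isolated), which undergoes an intramolecular Paal–Knorr condensation to 20.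

Step 20 (oxidative lactonisation beside an electron-rich pyrrole and an acid-labile pyrrolyl carbinol). The fallback sets out from homoallylic alcohol 27 and comes back at 31 through lactol 30, keeping the carbinol masked and finishing with a neutral oxidant. Et3SiOTf/2,6-lutidine gives the triethylsilyl ether F6. 9-BBN-H then NaBO3·4H2O gives the primary alcohol F7. Dess–Martin periodinane/NaHCO3 gives the aldehyde F8. Bu4NF/AcOH removes the silyl group and the hydroxy aldehyde closes to lactol 30, which Ag2CO3 on Celite in toluene at 80 °C oxidises to 31.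

Step 21 (site-selective enolisation of ring E in the presence of the ring D lactone, and trans selectivity). The fallback sets out from pyrrole 23 and comes back at 33, bringing C20 in with its methyl group already set. Friedel–Crafts acylation of C3 with (S)-methylsuccinic anhydride (BF3·OEt2, CH2Cl2, attack at the less hindered carbonyl) gives the keto acid F9. Me3SiCHN2 gives the keto ester F10. Reduction with (S)-2-methyl-CBS-oxazaborolidine and catecholborane at −78 °C gives the (18R)-hydroxy ester F11, which lactonises on mild base work-up to 33.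

**Further compounds**

F1 | step 14 | (3aS,4S,6R,7R,7aR)-7-ethyl-6-(4-hydroxybutyl)-5-methylidene-4-(prop-2-en-1-yl)hexahydro-1-benzofuran-2(3H)-one | CC[C@H]1[C@H]2OC(=O)C[C@H]2[C@H](CC=C)C(=C)[C@@H]1CCCCO
F2 | step 14 | methanesulfonate of F1 | CC[C@H]1[C@H]2OC(=O)C[C@H]2[C@H](CC=C)C(=C)[C@@H]1CCCCOS(C)(=O)=O
F3 | step 14 | (3aS,4S,6R,7R,7aR)-6-(4-azidobutyl)-7-ethyl-5-methylidene-4-(prop-2-en-1-yl)hexahydro-1-benzofuran-2(3H)-one | CC[C@H]1[C@H]2OC(=O)C[C@H]2[C@H](CC=C)C(=C)[C@@H]1CCCCN=[N+]=[N-]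
F4 | step 14 | 2-[(3aS,4S,6R,7R,7aR)-6-(4-azidobutyl)-7-ethyl-2,5-dioxooctahydro-1-benzofuran-4-yl]acetaldehyde | CC[C@H]1[C@H]2OC(=O)C[C@H]2[C@H](CC=O)C(=O)[C@@H]1CCCCN=[N+]=[N-]
F5 | step 14 | 2-[(3aS,4S,6R,7R,7aR)-6-(4-aminobutyl)-7-ethyl-2,5-dioxooctahydro-1-benzofuran-4-yl]acetaldehyde | CC[C@H]1[C@H]2OC(=O)C[C@H]2[C@H](CC=O)C(=O)[C@@H]1CCCCN
F6 | step 20 | (18R)-O-triethylsilyl ether of 27 | CC[C@H]1[C@H]2OC(=O)[C@@H](C)[C@H]2c2cc([C@H](O[Si](CC)(CC)CC)CC=C)n3c2[C@@H]1CCCC3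
F7 | step 20 | (9R,10R,11R,12S,13S)-3-[(1R)-4-hydroxy-1-(triethylsilyloxy)butyl] ring A–D lactone | CC[C@H]1[C@H]2OC(=O)[C@@H](C)[C@H]2c2cc([C@H](O[Si](CC)(CC)CC)CCCO)n3c2[C@@H]1CCCC3
F8 | step 20 | (9R,10R,11R,12S,13S)-3-[(1R)-4-oxo-1-(triethylsilyloxy)butyl] ring A–D lactone | CC[C@H]1[C@H]2OC(=O)[C@@H](C)[C@H]2c2cc([C@H](O[Si](CC)(CC)CC)CCC=O)n3c2[C@@H]1CCCC3
F9 | step 21 | (2S)-2-methyl-4-oxo-4-(ring A–D lactone-3-yl)butanoic acid (C18 keto acid) | CC[C@H]1[C@H]2OC(=O)[C@@H](C)[C@H]2c2cc(C(=O)C[C@H](C)C(=O)O)n3c2[C@@H]1CCCC3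
F10 | step 21 | methyl ester of F9 | CC[C@H]1[C@H]2OC(=O)[C@@H](C)[C@H]2c2cc(C(=O)C[C@H](C)C(=O)OC)n3c2[C@@H]1CCCC3
F11 | step 21 | methyl (2S,4R)-4-hydroxy-2-methyl-4-(ring A–D lactone-3-yl)butanoate | CC[C@H]1[C@H]2OC(=O)[C@@H](C)[C@H]2c2cc([C@H](O)C[C@H](C)C(=O)OC)n3c2[C@@H]1CCCC3
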